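Numbering: daucane numbering is used throughout. C1 is the methyl-bearing quaternary fusion carbon, C2 and C3 are the ring CH2 groups, C4 is the isopropyl carbinol, C5 the fusion CH, C6 the acyloxy carbon, C7 a CH2, C8=C9 the alkene (methyl on C8) and C10 a CH2. β is the face of the C1 methyl group, α the opposite face.

## Analysis of the target

The target is a daucane ester: a cyclopentane (C1–C5) trans-fused along C1–C5 to a cycloheptene (C1, C5–C10), acylated at C6 by 4-hydroxybenzoic acid. The four stereocentres are contiguous, (1R,4S,5S,6R), which is (3S,3aS,4R,8aR) in azulene numbering. H5 is α (trans fusion), the C4 hydroxyl is α (cis to H5, isopropyl β) and the C6 oxygen is β, so the two oxygens are anti and H5 and H6 are cis. The tertiary C4 alcohol lies β to C6 and is open to dehydration or retro-aldol cleavage whenever C6 is a ketone. The C8=C9 alkene is β,γ to any C6 carbonyl and slips into conjugation with base or acid. The aryl ester and the phenol do not survive hydride or strong base. The difficulty is the crowded C1–C5–C4 region (a quaternary carbon next to the fusion CH next to a fully substituted carbinol) on a seven-membered ring whose alkene must stay where it is. The strategy rests on one feature: C5 is the α-carbon of a C6 ketone and C4 lies three atoms from C1 (C1–C2–C3–C4). A C5=C6 enol ether can therefore attack the far carbon of a C3≡C4 alkyne hung on C1 and close the five-membered ring. That enol ether and the quaternary C1 are together the direct product of a rhodium vinylcarbenoid (4+3) cycloaddition.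

## Retrosynthetic reasoning

**Aryl ester (C6–O acyl bond).** Target 30 is cut to diol 27 and acid 28, whose phenol is masked as the acetate, via 29. This keeps the base- and hydride-sensitive ester out of every earlier step. The forward reaction must acylate the secondary C6 hydroxyl and not the tertiary C4 hydroxyl, then free the phenol without touching the aroate.

**C8 methyl and C6 carbinol (functional group changes).** Diol 27 is traced through allylic chloride 26 and triol 24 to keto ester 23. The C8 methyl is the ester that the carbenoid of the cycloaddition needs as its acceptor group. It is kept as the ester as long as possible because an acrylate alkene is inert to acid, to peroxide and to gold, where a plain trisubstituted C8=C9 alkene would compete. One hydride reagent reduces ester and C6 ketone together. It must reach C6 from the α face, and the primary allylic hydroxyl must then be removed in the presence of the other two.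

**C4–O and C5–H (C5–O bond of an epoxide).** Ketol 23 comes from epoxy ketone 22 by reductive cleavage of the C5–O bond α to the ketone. This is a net syn addition of H and OH to the α face of a C4=C5 alkene, which a hydride opening (inversion) cannot give. The epoxide face is set by a temporary α-hydroxyl at C6: 22 from epoxy alcohol 21, from allylic alcohol 20, from dienone 19 by reagent-controlled reduction. A base-mediated peroxide epoxidation of 19 was not chosen for two reasons. It would expose a β,γ-unsaturated ketone to base, and its facial control would rest only on the difference between the C1 methyl and the C10 ring CH2. The price is that C6 passes twice between ketone and alcohol.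

**Alkene position (C3=C4 to C4=C5).** Dienone 19 comes from the β,γ-enone 18 by an alkene shift into conjugation. This also erases the cis ring fusion of 18, so C4 and C5 can be set afresh from the planar enone.

**Key disconnection (C4–C5).** Enone 18 is cut between C4 and C5 to the silyl enol ether–alkyne 17. The cut is made here because C5 is the only nucleophilic carbon of the enol ether and the propargyl arm on C1 can reach it only through C4. One bond then closes the five-membered ring and puts the ketone at C6 and the isopropyl group on C4. The forward reaction needs attack by carbon, in the 5-endo mode, on an internal branched alkyne.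

**Seven-membered ring (C7–C8 and C1–C10).** Cycloheptadiene 17 is cut to silyloxydiene 11 and vinyldiazoacetate 15. Cyclopropanation of the enol ether alkene followed by Cope rearrangement forms the ring, the quaternary C1, the C8=C9 alkene and the C5=C6 enol ether in one operation. No separate, regiochemically doubtful enolisation of a cycloheptanone is then needed. The forward step must pick the enol ether alkene over the trisubstituted alkene and the alkyne, and must set C1.

**Building blocks.** Diene 11 comes from enone 9 by kinetic enolisation, and 9 from vinyl iodide 7 by acylation of the derived alkenyllithium. Iodide 7 comes from allylic bromide 4 and alkyne 5, and 4 from alcohol 3, made from 1 by carboalumination. The E geometry of the trisubstituted alkene is fixed in that first step, which matters because this geometry together with the catalyst decides C1. Diazo ester 15 comes from 12 by diazo transfer, reduction and dehydration.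

## Alternatives that were turned down

**Alternative 1:** The five-membered ring is made first as (S)-2-(bromomethyl)-2-methylcyclopentan-1-one A1, which maps onto C1–C5 with the C1 methyl and C10 (as CH2Br). The forward key step is an enantioselective bromination of the alkene of 1-(prop-1-en-2-yl)cyclobutan-1-ol A2 under a chiral phosphoric acid, with 1,2-shift of a ring CH2 (semipinacol) that enlarges the cyclobutanol and sets C1.
- For it: a catalytic asymmetric entry to the quaternary centre from a trivial substrate in a well-behaved reaction class. On the certainty of the stereodefining step it is at least as strong as the rhodium step chosen here.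
- Against it: A1 holds 7 of the 15 skeletal carbons and one of four stereocentres. Its only handle at C10 is a neopentyl bromide, a poor partner for chain extension. The ketone carbon (C5) must become the CH that carries C6, its α-carbon (C4) must receive both isopropyl and hydroxyl, and the seven-membered ring is still to be built.
- Comparison: the chosen strategy forms the seven-membered ring with C1 in one step and the five-membered ring in the next, with every carbon of the skeleton in place. It gives convergence and step economy in exchange for a less proven asymmetric step.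

**Alternative 2:** The seven-membered ring is made first from an aromatic precursor, as 2-bromo-3,6-dimethylcyclohepta-2,5-dien-1-one A3 (C6 carbonyl, C5 bromide, C1 and C8 methyls, C8=C9). The forward key step is gem-dibromocyclopropanation of the tetrasubstituted enol ether alkene of the Birch diene 1-methoxy-2,5-dimethylcyclohexa-1,4-diene A4, with silver-assisted opening in the same pot, which inserts C5 between C6 and C1.
- For it: cheap materials, and the C6 oxygen, the C8 methyl and the C8=C9 alkene arrive in their final form. On this point it is stronger than the chosen route, which has to turn an ester into the C8 methyl.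
- Against it: A3 is achiral. C1 would have to be made quaternary and stereodefined by conjugate addition to a β-methyl, α-bromo cycloheptadienone, a hindered acceptor with little asymmetric precedent. The five-membered ring would still need a C4–C5 bond formation from the bromide. The skipped dienone is prone to conjugation under the basic conditions such additions use.
- Comparison: the chosen strategy sets C1 in the ring-forming step under catalyst control and delivers the enol ether regiochemistry that the next ring closure needs. It pays with three steps to adjust C8.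

**Alternative 3:** Both rings are closed at once from the acyclic acyloxy enyne A6 to the hydroazulene A5 ((1S,4S), C5=C6 and C7=C8 alkenes, C6 pivalate, C4 triethylsilyl ether). The forward key step uses a cationic monovalent rhodium catalyst, which shifts the pivaloyloxy group from C7 to C6 and joins the resulting five-carbon unit (C5–C9) to the tethered C1=C10 alkene, forming C1–C5 and C9–C10.
- For it: the highest convergence of all four plans, with two rings and two bonds in one step and C4 already a carbinol. In ring-building economy it is stronger than the chosen route.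
- Against it: the alkene partner is 1,1-disubstituted and must create the quaternary C1 in the cycloaddition, the least favourable case for this reaction. C1 would be controlled only remotely by C4, which itself requires an enantioselective synthesis of an acyclic tertiary propargylic carbinol. A5 carries its alkene at C7=C8, so it would have to be moved out of conjugation to C8=C9 against the thermodynamic bias once C6 is a ketone.
- Comparison: the chosen strategy has C8=C9 in place from the start and sets C1 by the catalyst. It offers stepwise but controllable ring formation in place of a one-step bicyclisation of doubtful scope.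

Key step: step 10

Assumption: the sense of induction of Rh2(DOSP)4 in step 9 is taken from the usual model for donor/acceptor carbenoids with this catalyst family (S catalyst, methyl phenyldiazoacetate and styrene give the (1R,2S)-cyclopropane), which with the (E)-diene 11 calls for Rh2(S-DOSP)4; if the sense were opposite, Rh2(R-DOSP)4 would be used and nothing else would change.

## Route

Step 1
Reactants: 1 prop-2-yn-1-ol
Product: 3 (E)-3-iodo-2-methylprop-2-en-1-ol, via alkenylalane 2 (not isolated)
Conditions: AlMe3, Cp2ZrCl2 (0.25 equiv), CH2Cl2, 0 °C → rt; then I2, THF, −30 → 0 °C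
Reagents that add atoms: trimethylaluminium, C[Al](C)C; iodine, II
Why: Zirconium-catalysed carboalumination (Negishi) adds methyl and aluminium syn across the terminal alkyne with methyl on the internal carbon, and iodinolysis with retention gives the E iodide; this fixes the alkene geometry that later decides C1.

Step 2
Reactants: 3 (E)-3-iodo-2-methylprop-2-en-1-ol
Product: 4 (E)-3-bromo-1-iodo-2-methylprop-1-ene
Conditions: PBr3, Et2O, 0 °C
Reagents that add atoms: phosphorus tribromide, BrP(Br)Br
Why: Standard conversion of a primary allylic alcohol into the bromide; the iodine-bearing terminus makes allylic transposition unlikely and the alkene geometry is not touched.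

Step 3
Reactants: 5 3-methylbut-1-yne; 4 (E)-3-bromo-1-iodo-2-methylprop-1-ene
Product: 7 (E)-1-iodo-2,6-dimethylhept-1-en-4-yne, via alkynyl Grignard reagent 6 (not isolated)
Conditions: EtMgBr, THF, 0 °C → rt; then 4, CuBr·SMe2 (5 mol %), 0 °C → rt
Reagents that add atoms: none
Why: Copper-catalysed SN2 coupling of an alkynylmagnesium halide with a primary allylic bromide (1,4-enyne synthesis); the vinyl iodide is inert under these conditions.

Step 4
Reactants: 7 (E)-1-iodo-2,6-dimethylhept-1-en-4-yne
Product: 9 (E)-4,8-dimethylnon-3-en-6-yn-2-one, via alkenyllithium 8 (not isolated)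
Conditions: t-BuLi (2.1 equiv), Et2O, −78 °C; then MeC(O)N(OMe)Me, −78 → 0 °C
Reagents that add atoms: N-methoxy-N-methylacetamide, CON(C)C(C)=O
Why: Iodine–lithium exchange with retention of geometry and acylation by a Weinreb amide; the chelated adduct releases the enone only on quench, so the base-sensitive skipped enynone never meets the organolithium.

Step 5
Reactants: 9 (E)-4,8-dimethylnon-3-en-6-yn-2-one
Product: 11 tert-butyl{[(3E)-4,8-dimethylnona-1,3-dien-6-yn-2-yl]oxy}dimethylsilane, via lithium dienolate 10 (not isolated)
Conditions: i-Pr2NLi, THF, −78 °C (ketone added to base); then TBSCl, DMPU, −78 → 0 °C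
Reagents that add atoms: tert-butyldimethylsilyl chloride, CC(C)(C)[Si](C)(C)Cl
Why: Kinetic deprotonation of an enone by a lithium amide takes the α′ methyl proton (cross-conjugated dienolate), and O-silylation gives the 2-silyloxy-1,3-diene; the E alkene is not involved.

Step 6
Reactants: 12 methyl acetoacetate
Product: 13 methyl 2-diazo-3-oxobutanoate
Conditions: 4-acetamidobenzenesulfonyl azide, Et3N, MeCN, 0 °C → rt
Reagents that add atoms: 4-acetamidobenzenesulfonyl azide, CC(=O)Nc1ccc(cc1)S(=O)(=O)N=[N+]=[N-]
Why: Regitz diazo transfer to an active methylene compound.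

Step 7
Reactants: 13 methyl 2-diazo-3-oxobutanoate
Product: 14 methyl 2-diazo-3-hydroxybutanoate (racemic)
Conditions: NaBH4, MeOH, 0 °C
Reagents that add atoms: none
Why: Borohydride reduces the ketone and leaves the diazo ester; the new stereocentre is lost in the next step.

Step 8
Reactants: 14 methyl 2-diazo-3-hydroxybutanoate
Product: 15 methyl 2-diazobut-3-enoate
Conditions: POCl3, Et3N, CH2Cl2, 0 °C; used at once as a cold solution
Reagents that add atoms: none
Why: Dehydration through the phosphorodichloridate gives the vinyldiazoacetate; it is used immediately because it cyclises to a pyrazole on standing.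

Step 9
Reactants: 11 tert-butyl{[(3E)-4,8-dimethylnona-1,3-dien-6-yn-2-yl]oxy}dimethylsilane; 15 methyl 2-diazobut-3-enoate
Product: 17 methyl (4S)-6-[(tert-butyldimethylsilyl)oxy]-4-methyl-4-(4-methylpent-2-yn-1-yl)cyclohepta-1,5-diene-1-carboxylate, via cis-divinylcyclopropane 16 (not isolated)
Conditions: Rh2(S-DOSP)4 (1 mol %), hexane, 15 added slowly at −26 °C, then rt; then 70 °C
Reagents that add atoms: none
Why: Tandem cyclopropanation–Cope rearrangement of a divalent rhodium vinylcarbenoid with a diene: the carbenoid takes the electron-rich 1,1-disubstituted enol ether alkene in preference to the trisubstituted alkene and the internal alkyne, and the cis-divinylcyclopropane 16 rearranges through a boat. C1 is set by the catalyst (face of cyclopropanation) together with the E geometry of 11 (methyl inside, propargyl arm outside in the boat). The inside methyl slows the Cope step, hence the final heating.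

Step 10
Reactants: 17 methyl (4S)-6-[(tert-butyldimethylsilyl)oxy]-4-methyl-4-(4-methylpent-2-yn-1-yl)cyclohepta-1,5-diene-1-carboxylate
Product: 18 methyl 8a-methyl-4-oxo-3-(propan-2-yl)-1,3a,4,5,8,8a-hexahydroazulene-6-carboxylate, cis-fused (H5 β, C3=C4 alkene, C6 ketone)
Conditions: Ph3PAuCl (10 mol %), AgBF4 (10 mol %), CH2Cl2–MeOH (10:1), 40 °C
Reagents that add atoms: none
Why: The cationic monovalent gold species from Ph3PAuCl and AgBF4 coordinates the C3≡C4 alkyne, and C5 of the silyl enol ether adds anti to gold at C4, the far alkyne carbon, to give a vinylgold species at C3 and a silyloxocarbenium ion at C6. Methanol removes the silyl group to leave the C6 ketone, and protodeauration at C3 frees the catalyst and leaves the C3=C4 alkene. The closest known reaction type is the gold-catalysed carbocyclisation of cyclic silyl enol ethers onto pendant alkynes beside a quaternary carbon under these conditions; the alkyne here is internal and α-branched, which is less usual than a terminal or iodo alkyne. The five-membered ring (C1–C2–C3–C4–C5) closes in the 5-endo-dig mode, with both alkyne carbons in the ring. The new stereocentre C5 is controlled by the tether: the propargyl arm on C1 can reach only the face of C5 on which it lies, so the fusion is cis (H5 syn to the C1 methyl); this centre is erased in step 11 and need not be the final one. The step needs attack by carbon and not oxygen, and 5-endo and not 4-exo closure: attack at C3 would close a four-membered ring, and the silylated oxygen is a poor nucleophile. The position of the enol ether (C5=C6, not C6=C7) was fixed in step 9, so no enolisation is needed. The acrylate alkene is too electron-poor to be activated by gold.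

Step 11
Reactants: 18 cis-fused β,γ-enone
Product: 19 methyl 8a-methyl-4-oxo-3-(propan-2-yl)-1,2,4,5,8,8a-hexahydroazulene-6-carboxylate (C4=C5 alkene conjugated with the C6 ketone)
Conditions: TsOH·H2O (10 mol %), PhH, 50 °C
Reagents that add atoms: none
Why: Acid-catalysed alkene migration through the C5 dienol and the tertiary C4 cation gives the tetrasubstituted conjugated enone and removes the C5 stereocentre. The C8=C9 alkene is held in place by the ester: an acrylate resists protonation, and γ-protonation of a C7 dienol would put positive charge on the ester-bearing C8.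

Step 12
Reactants: 19 conjugated dienone ester
Product: 20 methyl 4-hydroxy-8a-methyl-3-(propan-2-yl)-1,2,4,5,8,8a-hexahydroazulene-6-carboxylate, hydroxyl anti to the 8a-methyl (6α-OH)
Conditions: (R)-Me-CBS oxazaborolidine (0.3 equiv), catecholborane (1.5 equiv), PhMe, −78 °C
Reagents that add atoms: none
Why: Corey–Bakshi–Shibata reduction: the fully substituted alkenyl carbon C5 acts as the large group and C7H2 as the small one, so the (R)-catalyst should deliver hydride to the β face and give the 6α-alcohol. Selectivity is reagent-controlled; the ester is not reduced.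

Step 13
Reactants: 20 6α-allylic alcohol
Product: 21 methyl 3,3a-epoxy-4-hydroxy-8a-methyl-3-(propan-2-yl)-1,2,3,3a,4,5,8,8a-octahydroazulene-6-carboxylate (4α,5α-epoxide, 6α-OH)
Conditions: VO(acac)2 (5 mol %), t-BuOOH, CH2Cl2, 0 °C
Reagents that add atoms: tert-butyl hydroperoxide, CC(C)(C)OO
Why: Hydroxyl-directed epoxidation with a vanadium catalyst delivers oxygen to the allylic C4=C5 alkene on the face of the C6 hydroxyl, which sets the C4–O bond α. The electron-poor acrylate alkene does not react.

Step 14
Reactants: 21 epoxy alcohol
Product: 22 methyl 3,3a-epoxy-8a-methyl-4-oxo-3-(propan-2-yl)-1,2,3,3a,4,5,8,8a-octahydroazulene-6-carboxylate (4α,5α-epoxide)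
Conditions: Dess–Martin periodinane, NaHCO3, CH2Cl2, 0 °C → rt
Reagents that add atoms: none
Why: Buffered Dess–Martin oxidation removes the temporary C6 stereocentre without base, so the C8=C9 alkene stays out of conjugation.

Step 15
Reactants: 22 α,β-epoxy ketone
Product: 23 methyl (3S,3aR,8aR)-3-hydroxy-8a-methyl-4-oxo-3-(propan-2-yl)-1,2,3,3a,4,5,8,8a-octahydroazulene-6-carboxylate (4α-OH, H5 α, trans-fused)
Conditions: SmI2 (2.5 equiv), THF–MeOH, −90 °C
Reagents that add atoms: none
Why: Samarium diiodide cleaves the C–O bond α to the ketone of an α,β-epoxy ketone to give the β-hydroxy ketone, with the C4–O bond untouched. The enolate should be protonated at C5 from the α face, away from the C1 methyl and the C4 isopropyl and next to the C4 oxygen, which gives the trans ring fusion.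

Step 16
Reactants: 23 ketol ester
Product: 24 (3S,3aS,4R,8aR)-6-(hydroxymethyl)-8a-methyl-3-(propan-2-yl)-1,2,3,3a,4,5,8,8a-octahydroazulene-3,4-diol (6β-OH)
Conditions: i-Bu2AlH (6 equiv), CH2Cl2, −78 → 0 °C; Rochelle salt work-up
Reagents that add atoms: none
Why: The aluminium hydride reduces the ketone and, by 1,2-reduction, the conjugated ester. Hydride should reach C6 from the α face, because the β face is screened by the C1 methyl and the C4 isopropyl, giving the 6β-alcohol.

Step 17
Reactants: 24 triol
Product: 26 (3S,3aS,4R,8aR)-6-(chloromethyl)-8a-methyl-3-(propan-2-yl)-1,2,3,3a,4,5,8,8a-octahydroazulene-3,4-diol, via allylic mesylate 25 (not isolated)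
Conditions: MsCl, LiCl, 2,4,6-collidine, DMF, 0 °C
Reagents that add atoms: methanesulfonyl chloride, CS(=O)(=O)Cl (into 25); lithium chloride, [Li+].[Cl-]
Why: Selective sulfonylation of the primary allylic hydroxyl and displacement by chloride in the same flask; the hindered secondary and the tertiary hydroxyl do not react with the weak base.

Step 18
Reactants: 26 allylic chloride
Product: 27 (3S,3aS,4R,8aR)-6,8a-dimethyl-3-(propan-2-yl)-1,2,3,3a,4,5,8,8a-octahydroazulene-3,4-diol
Conditions: LiEt3BH (excess), THF, 0 °C
Reagents that add atoms: none
Why: SN2 displacement of a primary allylic chloride by hydride gives the C8 methyl without allylic transposition; the free hydroxyls only consume extra hydride.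

Step 19
Reactants: 27 diol; 28 4-acetoxybenzoic acid
Product: 29 (3S,3aS,4R,8aR)-3-hydroxy-6,8a-dimethyl-3-(propan-2-yl)-1,2,3,3a,4,5,8,8a-octahydroazulen-4-yl 4-acetoxybenzoate
Conditions: EDC·HCl, DMAP, CH2Cl2, rt
Reagents that add atoms: none
Why: Steglich esterification acylates the secondary C6 hydroxyl; the tertiary C4 hydroxyl is inert under these conditions.

Step 20
Reactants: 29 acetoxybenzoate
Product: 30 (3S,3aS,4R,8aR)-3-hydroxy-6,8a-dimethyl-3-(propan-2-yl)-1,2,3,3a,4,5,8,8a-octahydroazulen-4-yl 4-hydroxybenzoate (target)
Conditions: pyrrolidine, CH2Cl2, 0 °C → rt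
Reagents that add atoms: none
Why: Aminolysis of the aryl acetate is much faster than attack on the hindered secondary aroate, so the phenol is freed and the ester stays.

## Compound list

1 | prop-2-yn-1-ol | C#CCO | starting material
2 | (E)-[3-(dimethylaluminiooxy)-2-methylprop-1-enyl]dimethylalane | C[Al](C)OC/C(C)=C/[Al](C)C | intermediate
3 | (E)-3-iodo-2-methylprop-2-en-1-ol | OC/C(C)=C/I | intermediate
4 | (E)-3-bromo-1-iodo-2-methylprop-1-ene | BrC/C(C)=C/I | intermediate
5 | 3-methylbut-1-yne | CC(C)C#C | starting material
6 | (3-methylbut-1-yn-1-yl)magnesium bromide | CC(C)C#C[Mg]Br | intermediate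
7 | (E)-1-iodo-2,6-dimethylhept-1-en-4-yne | CC(C)C#CC/C(C)=C/I | intermediate
8 | [(E)-2,6-dimethylhept-1-en-4-yn-1-yl]lithium | CC(C)C#CC/C(C)=C/[Li] | intermediate
9 | (E)-4,8-dimethylnon-3-en-6-yn-2-one | CC(=O)/C=C(\C)CC#CC(C)C | intermediate
10 | lithium (3E)-4,8-dimethylnona-1,3-dien-6-yn-2-olate | [Li]OC(=C)/C=C(\C)CC#CC(C)C | intermediate
11 | tert-butyl{[(3E)-4,8-dimethylnona-1,3-dien-6-yn-2-yl]oxy}dimethylsilane | C=C(O[Si](C)(C)C(C)(C)C)/C=C(\C)CC#CC(C)C | intermediate
12 | methyl acetoacetate | CC(=O)CC(=O)OC | starting material
13 | methyl 2-diazo-3-oxobutanoate | CC(=O)C(=[N+]=[N-])C(=O)OC | intermediate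
14 | methyl 2-diazo-3-hydroxybutanoate (racemic) | CC(O)C(=[N+]=[N-])C(=O)OC | intermediate
15 | methyl 2-diazobut-3-enoate | C=CC(=[N+]=[N-])C(=O)OC | intermediate
16 | methyl 2-[(tert-butyldimethylsilyl)oxy]-2-[(E)-2,6-dimethylhept-1-en-4-yn-1-yl]-1-vinylcyclopropane-1-carboxylate, the two alkenyl groups cis, ester trans to the dienyl arm | COC(=O)[C@]1(C=C)C[C@@]1(O[Si](C)(C)C(C)(C)C)/C=C(\C)CC#CC(C)C | intermediate
17 | methyl (4S)-6-[(tert-butyldimethylsilyl)oxy]-4-methyl-4-(4-methylpent-2-yn-1-yl)cyclohepta-1,5-diene-1-carboxylate | COC(=O)C1=CC[C@@](C)(CC#CC(C)C)C=C(O[Si](C)(C)C(C)(C)C)C1 | intermediate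
18 | methyl 8a-methyl-4-oxo-3-(propan-2-yl)-1,3a,4,5,8,8a-hexahydroazulene-6-carboxylate, cis-fused (H5 and C1 methyl both β) | COC(=O)C1=CC[C@@]2(C)CC=C(C(C)C)[C@H]2C(=O)C1 | intermediate
19 | methyl 8a-methyl-4-oxo-3-(propan-2-yl)-1,2,4,5,8,8a-hexahydroazulene-6-carboxylate | COC(=O)C1=CC[C@@]2(C)CCC(C(C)C)=C2C(=O)C1 | intermediate
20 | methyl 4-hydroxy-8a-methyl-3-(propan-2-yl)-1,2,4,5,8,8a-hexahydroazulene-6-carboxylate, 6α-OH (anti to the C1 methyl) | COC(=O)C1=CC[C@@]2(C)CCC(C(C)C)=C2[C@@H](O)C1 | intermediate
21 | methyl 3,3a-epoxy-4-hydroxy-8a-methyl-3-(propan-2-yl)-1,2,3,3a,4,5,8,8a-octahydroazulene-6-carboxylate, epoxide and hydroxyl both α | COC(=O)C1=CC[C@@]2(C)CC[C@@]3(C(C)C)O[C@@]23[C@@H](O)C1 | intermediate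
22 | methyl 3,3a-epoxy-8a-methyl-4-oxo-3-(propan-2-yl)-1,2,3,3a,4,5,8,8a-octahydroazulene-6-carboxylate, epoxide α | COC(=O)C1=CC[C@@]2(C)CC[C@@]3(C(C)C)O[C@@]23C(=O)C1 | intermediate
23 | methyl (3S,3aR,8aR)-3-hydroxy-8a-methyl-4-oxo-3-(propan-2-yl)-1,2,3,3a,4,5,8,8a-octahydroazulene-6-carboxylate | COC(=O)C1=CC[C@@]2(C)CC[C@](O)(C(C)C)[C@@H]2C(=O)C1 | intermediate
24 | (3S,3aS,4R,8aR)-6-(hydroxymethyl)-8a-methyl-3-(propan-2-yl)-1,2,3,3a,4,5,8,8a-octahydroazulene-3,4-diol | OCC1=CC[C@@]2(C)CC[C@](O)(C(C)C)[C@@H]2[C@H](O)C1 | intermediate
25 | [(3S,3aS,4R,8aR)-3,4-dihydroxy-8a-methyl-3-(propan-2-yl)-1,2,3,3a,4,5,8,8a-octahydroazulen-6-yl]methyl methanesulfonate | CS(=O)(=O)OCC1=CC[C@@]2(C)CC[C@](O)(C(C)C)[C@@H]2[C@H](O)C1 | intermediate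
26 | (3S,3aS,4R,8aR)-6-(chloromethyl)-8a-methyl-3-(propan-2-yl)-1,2,3,3a,4,5,8,8a-octahydroazulene-3,4-diol | ClCC1=CC[C@@]2(C)CC[C@](O)(C(C)C)[C@@H]2[C@H](O)C1 | intermediate
27 | (3S,3aS,4R,8aR)-6,8a-dimethyl-3-(propan-2-yl)-1,2,3,3a,4,5,8,8a-octahydroazulene-3,4-diol | CC1=CC[C@@]2(C)CC[C@](O)(C(C)C)[C@@H]2[C@H](O)C1 | intermediate
28 | 4-acetoxybenzoic acid | CC(=O)Oc1ccc(cc1)C(=O)O | starting material
29 | (3S,3aS,4R,8aR)-3-hydroxy-6,8a-dimethyl-3-(propan-2-yl)-1,2,3,3a,4,5,8,8a-octahydroazulen-4-yl 4-acetoxybenzoate | CC1=CC[C@@]2(C)CC[C@](O)(C(C)C)[C@@H]2[C@H](OC(=O)c2ccc(OC(C)=O)cc2)C1 | intermediate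
30 | (3S,3aS,4R,8aR)-3-hydroxy-6,8a-dimethyl-3-(propan-2-yl)-1,2,3,3a,4,5,8,8a-octahydroazulen-4-yl 4-hydroxybenzoate | CC1=CC[C@@]2(C)CC[C@](O)(C(C)C)[C@@H]2[C@H](OC(=O)c2ccc(O)cc2)C1 | target

## Step count and least certain steps

Total step count: 20. Longest linear sequence: 17 steps (steps 1–5 and 9–20); steps 6–8 form the three-step branch to 15.

**Step 10 (key step).** Attack of C5 on the isopropyl-bearing alkyne carbon may be slow for steric reasons. Methanolysis of the silyl enol ether, which loses both the nucleophile and its regiochemistry, or addition of methanol to the alkyne could then overtake cyclisation. The fallback closes the ring on an alkyne carbon that carries iodine and adds the isopropyl group afterwards. It sets out from 4 and returns at 18.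
- Copper-catalysed coupling of 4 with commercial lithium (trimethylsilyl)acetylide gives trimethyl[(4E)-5-iodo-4-methylpent-4-en-1-yn-1-yl]silane F1.
- Iodine–lithium exchange and acylation as in step 4 give (3E)-4-methyl-7-(trimethylsilyl)hept-3-en-6-yn-2-one F2.
- AgNO3 (catalytic) with N-iodosuccinimide exchanges silicon for iodine and gives (3E)-7-iodo-4-methylhept-3-en-6-yn-2-one F3.
- Enolisation and silylation as in step 5 give tert-butyl{[(3E)-7-iodo-4-methylhepta-1,3-dien-6-yn-2-yl]oxy}dimethylsilane F4.
- Cycloaddition with 15 as in step 9 gives methyl 6-[(tert-butyldimethylsilyl)oxy]-4-(3-iodoprop-2-yn-1-yl)-4-methylcyclohepta-1,5-diene-1-carboxylate F5.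
- The gold cyclisation under the conditions of step 10, here in its best documented form, gives cis-fused methyl 3-iodo-8a-methyl-4-oxo-1,3a,4,5,8,8a-hexahydroazulene-6-carboxylate F6.
- A Negishi coupling of F6 with i-PrZnBr (Pd(OAc)2, CPhos, THF) installs the isopropyl group and gives 18.

**Step 9.** Enantiofacial control may be incomplete, because the alkene that is cyclopropanated carries two groups of similar size (silyloxy and alkenyl). The Cope step may also lag, since the boat has a methyl group inside; heat answers that. Insertion of the carbenoid into the doubly activated C–H bonds between alkene and alkyne is a further possible diversion. The fallback gives up catalyst control and separates the enantiomers later as diastereomers. It sets out from 11 and 15 and returns at 20.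
- With the achiral catalyst Rh2(OPiv)4 the cycloaddition gives 17 as a racemate with the enantiomer of 17 F7.
- Steps 10 and 11 carry the mixture to 18 and 19 together with the enantiomer of 18 F8 and the enantiomer of 19 F9.
- In step 12 the (R)-oxazaborolidine sets the same absolute configuration at C6 in both enantiomers of the ketone. F9 therefore gives the alcohol with hydroxyl syn to the C1 methyl F10, a diastereomer of 20 that is removed by chromatography.

**Step 11.** The isomerisation may run on. The C8=C9 alkene could drift into conjugation with C6 through the C7 dienol, or a hydride shift in the C4 cation could lead to the isopropylidene isomer. The fallback replaces the proton shuttle by addition and elimination, and sets out from 18 and returns at 19.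
- Dry HCl in CH2Cl2 at −40 °C adds to the C3=C4 alkene in the Markovnikov sense and gives the tertiary chloride methyl 3-chloro-8a-methyl-4-oxo-3-(propan-2-yl)-1,2,3,3a,4,5,8,8a-octahydroazulene-6-carboxylate F11.
- Et3N at 0 °C removes HCl through the C5 enolate (E1cB), which is far faster than any proton shift at C7/C9, and gives 19.

**Step 12.** Facial selectivity may be poor, because the reagent must deliver hydride to the β face, the face that carries the C1 methyl (a mismatched case). The fallback accepts the substrate's own preference and inverts. It sets out from 19 and returns at 20.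
- Luche reduction (NaBH4, CeCl3·7H2O, MeOH, −78 °C) gives the 6β-alcohol methyl 4-hydroxy-8a-methyl-3-(propan-2-yl)-1,2,4,5,8,8a-hexahydroazulene-6-carboxylate F12.
- A Mitsunobu reaction (4-nitrobenzoic acid, PPh3, diisopropyl azodicarboxylate) inverts C6 and gives the 6α-(4-nitrobenzoate) F13.
- Methanolysis (K2CO3, MeOH, 0 °C) gives 20.

**Step 16.** Hydride may be delivered to the wrong face of C6 if an aluminium chelate between the C4 alkoxide and the ketone turns the carbonyl group. Retro-aldol cleavage of the aluminium aldolate is a second concern. The fallback sets C6 by intramolecular delivery. It sets out from 23 and returns at 24.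
- Evans–Saksena reduction with Me4NBH(OAc)3 (MeCN–AcOH, −30 °C) transfers hydride from boron bound to the α C4 hydroxyl to the α face of C6. It gives methyl 3,4-dihydroxy-8a-methyl-3-(propan-2-yl)-1,2,3,3a,4,5,8,8a-octahydroazulene-6-carboxylate F14 (4α-OH, 6β-OH).
- i-Bu2AlH then reduces only the ester and gives 24.

## Further compounds

F1 | step 10 | trimethyl[(4E)-5-iodo-4-methylpent-4-en-1-yn-1-yl]silane | C[Si](C)(C)C#CC/C(C)=C/I
F2 | step 10 | (3E)-4-methyl-7-(trimethylsilyl)hept-3-en-6-yn-2-one | CC(=O)/C=C(\C)CC#C[Si](C)(C)C
F3 | step 10 | (3E)-7-iodo-4-methylhept-3-en-6-yn-2-one | CC(=O)/C=C(\C)CC#CI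
F4 | step 10 | tert-butyl{[(3E)-7-iodo-4-methylhepta-1,3-dien-6-yn-2-yl]oxy}dimethylsilane | C=C(O[Si](C)(C)C(C)(C)C)/C=C(\C)CC#CI
F5 | step 10 | methyl 6-[(tert-butyldimethylsilyl)oxy]-4-(3-iodoprop-2-yn-1-yl)-4-methylcyclohepta-1,5-diene-1-carboxylate (C4 arranged as in 17) | COC(=O)C1=CC[C@@](C)(CC#CI)C=C(O[Si](C)(C)C(C)(C)C)C1
F6 | step 10 | methyl 3-iodo-8a-methyl-4-oxo-1,3a,4,5,8,8a-hexahydroazulene-6-carboxylate, cis-fused | COC(=O)C1=CC[C@@]2(C)CC=C(I)[C@H]2C(=O)C1
F7 | step 9 | methyl (4R)-6-[(tert-butyldimethylsilyl)oxy]-4-methyl-4-(4-methylpent-2-yn-1-yl)cyclohepta-1,5-diene-1-carboxylate (enantiomer of 17) | COC(=O)C1=CC[C@](C)(CC#CC(C)C)C=C(O[Si](C)(C)C(C)(C)C)C1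
F8 | step 9 | enantiomer of 18 | COC(=O)C1=CC[C@]2(C)CC=C(C(C)C)[C@@H]2C(=O)C1
F9 | step 9 | enantiomer of 19 | COC(=O)C1=CC[C@]2(C)CCC(C(C)C)=C2C(=O)C1
F10 | step 9 | methyl 4-hydroxy-8a-methyl-3-(propan-2-yl)-1,2,4,5,8,8a-hexahydroazulene-6-carboxylate from F9, hydroxyl syn to the 8a-methyl | COC(=O)C1=CC[C@]2(C)CCC(C(C)C)=C2[C@@H](O)C1
F11 | step 11 | methyl 3-chloro-8a-methyl-4-oxo-3-(propan-2-yl)-1,2,3,3a,4,5,8,8a-octahydroazulene-6-carboxylate (C4 epimers) | COC(=O)C1=CC[C@@]2(C)CCC(Cl)(C(C)C)[C@H]2C(=O)C1
F12 | step 12 | methyl 4-hydroxy-8a-methyl-3-(propan-2-yl)-1,2,4,5,8,8a-hexahydroazulene-6-carboxylate, 6β-OH (syn to the C1 methyl) | COC(=O)C1=CC[C@@]2(C)CCC(C(C)C)=C2[C@H](O)C1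
F13 | step 12 | methyl 8a-methyl-4-[(4-nitrobenzoyl)oxy]-3-(propan-2-yl)-1,2,4,5,8,8a-hexahydroazulene-6-carboxylate, 6α-ester | COC(=O)C1=CC[C@@]2(C)CCC(C(C)C)=C2[C@@H](OC(=O)c2ccc(cc2)[N+](=O)[O-])C1
F14 | step 16 | methyl 3,4-dihydroxy-8a-methyl-3-(propan-2-yl)-1,2,3,3a,4,5,8,8a-octahydroazulene-6-carboxylate (4α-OH, H5 α, 6β-OH) | COC(=O)C1=CC[C@@]2(C)CC[C@](O)(C(C)C)[C@@H]2[C@H](O)C1
A1 | alternative 1 | (S)-2-(bromomethyl)-2-methylcyclopentan-1-one | BrC[C@@]1(C)CCCC1=O
A2 | alternative 1 | 1-(prop-1-en-2-yl)cyclobutan-1-ol | CC(=C)C1(O)CCC1
A3 | alternative 2 | 2-bromo-3,6-dimethylcyclohepta-2,5-dien-1-one | CC1=CCC(C)=C(Br)C(=O)C1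
A4 | alternative 2 | 1-methoxy-2,5-dimethylcyclohexa-1,4-diene | COC1=C(C)CC=C(C)C1
A5 | alternative 3 | 6,8a-dimethyl-3-(propan-2-yl)-3-[(triethylsilyl)oxy]-1,2,3,7,8,8a-hexahydroazulen-4-yl 2,2-dimethylpropanoate, (1S,4S) in daucane numbering | CC1=CC(OC(=O)C(C)(C)C)=C2[C@@](O[Si](CC)(CC)CC)(C(C)C)CC[C@]2(C)CC1
A6 | alternative 3 | 2,9-dimethyl-6-(propan-2-yl)-6-[(triethylsilyl)oxy]deca-1,9-dien-4-yn-3-yl 2,2-dimethylpropanoate (carbinol carbon arranged as C4 of A5) | C=C(C)C(OC(=O)C(C)(C)C)C#C[C@@](O[Si](CC)(CC)CC)(C(C)C)CCC(C)=C
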